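A small charge of E, half of the J in the red run, is what I must judge before I charge twice as much. The decision is whether the share of Z survives the larger charge.

| flask | J | E | G | temperature | remark | time |
|---|---|---|---|---|---|---|
| red | 2 M | 1 M | 200 mM (held) | −40 °C | run made earlier |  |
| Monday's | 2.0 M | 2.00 M | 200 mM (held) | −40 °C |  | 2.0 h |
| Friday's | 2.0 M | 2.00 M | 200 mM (held) | −20 °C |  | 2.0 h |
| Wednesday's | 2.0 M | 2.00 M | 200 mM (held) | 0 °C |  | 2.0 h |

red run (percent of the J charged)

| time / min | Z / % | Q / % |
|---|---|---|
| 3.00 | 0 | 0 |
| 5.00 | 1.1 | 4.5 |
| 8.00 | 3.4 | 7.1 |
| 12.0 | 4.8 | 8.1 |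
| 20.0 | 11.8 | 14.3 |
| 40.0 | 22.4 | 26.3 |

(scatter of a reading: 1 percentage point)

- at the start none of G is in solution
- the earlier runs do not show what temperature does; that part of a forecast is a guess

- which flask leads in share of Z in all that became Z or Q ("all alike" within 1.5 percentage points) (Monday's / Friday's / Wednesday's / all alike)
- share of Z in all that became Z or Q, Monday's
- share of Z in all that became Z or Q, Friday's
- share of Z in all that became Z or Q, Wednesday's

I assume that each Q costs one E and that dissolved G holds level after the first minutes. Z then forms against Q as a fixed number over the fraction of E left. Between 20.0 min and 40.0 min of the red run, the readings of Q put the fraction of E left at 71.4 % and then 47.4 %, while Z gains 11 percentage points of the J. Dividing that gain, taken as a fraction of the E charge, by the fall in the logarithm of the fraction left gives 0.517. Monday's charge of E is larger, so its number is 0.259, my competition number: a selectivity factor at this level of dissolved G, expressed in fractions of the E charge. It is a reading, and each reading behind it is good to 1 point.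

Now I solve Monday's flask at both ends. At one end, with E still whole and dissolved G level, a step gives a Z share of 20.6 %. At the other end, once J is used up, equal charges make the fraction of Z equal to the fraction of E left. Joining the ends, Z is the number times the logarithm of the reciprocal of the fraction left, and that fraction is the Z fraction itself. A trial of a third returns 28.4 %, which returns 32.5 %, and the root lies between, near 30.5 %. That is less than the 46.0 % at the red run's last reading. So I charge Monday's as written, expect the share of Z to fall below that reading, and sample E left. The runs do not show what warming does, so I carry no number to Friday's or Wednesday's.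

The forecast names Monday's as leader, with 47 %, 43 % and 39 %, and holds that "E has little effect on the split"; for Monday's it differs from my 30.5 %.

Monday's gives 29.9 %, Friday's 33.1 % and Wednesday's 16.3 %, so Friday's leads. In Monday's, J still stands at 12 % at 2.00 h, and the share reaches 31.7 % at 20.0 h.

    G ⇌ D, rate k1*(csat - [D]) (kL = 0.0337 s⁻¹)
    E + X → Q (k = 0.0238 M⁻¹ s⁻¹, Ea = 39.0 kJ mol⁻¹)
    J → X (k = 0.00657 s⁻¹, Ea = 76.0 kJ mol⁻¹)
    D + X → Z (k = 0.100 M⁻¹ s⁻¹, Ea = 49.0 kJ mol⁻¹)
    (constants at −20 °C)

In Monday's at 2.00 h, E left at 39 % puts 0.259 at a Z of 24.4 %, beside the 26.2 % that stands there. Wednesday's, with J at 0 %, returns 0.0903 from the same rule, a third of 0.259.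

All runs come from a simulation with constants of no real substance; noise was put on by code.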